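**Retrosynthetic overview**

- The target is a (3R,4R)-3,4-dibenzylbutyrolactone (ring A on the C3 benzyl, ring B on the C4 benzyl) whose ring B carries, ortho to its phenol, an (S)-CH(CH2OH)–C(=O)–aryl unit (ring C). The plan rests on the lactone C5, an unsubstituted O–CH2 next to the trans C3/C4 pair: it is carried as a chiral menthyl acetal carbon that steers both benzylic C–C bonds and is then reduced to CH2.
- Late disconnections: ring C ketone ⇐ arylcerium addition to an α-aryl aldehyde, then oxidation; aldehyde ⇐ ozonolysis of a propenyl group; side-chain stereocentre ⇐ aromatic Claisen rearrangement with 1,3-chirality transfer from an (R)-secondary allyl aryl ether (Mitsunobu, inversion).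
- Key disconnection: the C4–C(benzylic, ring B) and C3–CH2(ring A) bonds ⇐ conjugate addition of the lithiated ring B dithiane to the (5R)-menthyloxybutenolide and benzylation of the resulting enolate in the same flask.
- Rings: no ring is built. The lactone ring comes from the furan of furfural, is opened and re-closed once when the acetal carbon is reduced; rings A, B and C are bought as vanillin-type arenes.
- Protection: benzyl on the ring A and ring C phenols and on the primary alcohol (all removed at the end), triisopropylsilyl on ring B (removed selectively before the etherification).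

Key step: step 6

Remark: the benzylic centre α to the ring C ketone is taken to be configurationally stable only under neutral conditions, so the ketone is unveiled in the last two steps and never meets base; 9, 19, 20 and 26 are taken as purchased.

**Route**

Step 1
Reactants: 1 furfural
Product: 2 5-hydroxyfuran-2(5H)-one (racemic)
Conditions: O2, hν (visible), rose bengal (cat.), MeOH, rt
Reagents that add atoms: dioxygen, O=O
Why: Dye-sensitised [4+2] photooxygenation of the furan by singlet oxygen gives an endoperoxide that fragments in methanol with loss of the formyl carbon as methyl formate, the established entry to the racemic γ-hydroxybutenolide.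

Step 2
Reactants: 2 5-hydroxyfuran-2(5H)-one; 3 (−)-menthol
Product: 4 (5R)-5-(l-menthyloxy)furan-2(5H)-one
Conditions: p-TsOH (cat.), toluene, reflux (Dean–Stark); crystallisation from petroleum ether, mother liquor re-equilibrated with acid
Reagents that add atoms: none
Why: Acid-catalysed acetalisation of the lactol gives both C5 epimers, which interconvert through the oxocarbenium ion, so crystallisation of the less soluble (5R) epimer with recycling of the mother liquor sets C5 by crystallisation-induced selection with (−)-menthol as auxiliary.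

Step 3
Reactants: 5 vanillin; 6 1,3-propanedithiol
Product: 7 2-(4-hydroxy-3-methoxyphenyl)-1,3-dithiane
Conditions: BF3·OEt2 (cat.), CH2Cl2, 0 °C → rt
Reagents that add atoms: none
Why: Lewis-acid-catalysed dithioacetalisation of the aryl aldehyde, which the free phenol does not disturb.

Step 4
Reactants: 7 2-(4-hydroxy-3-methoxyphenyl)-1,3-dithiane
Product: 8 2-(3-methoxy-4-triisopropylsilyloxyphenyl)-1,3-dithiane
Conditions: TIPSCl, imidazole, DMF, rt
Reagents that add atoms: triisopropylsilyl chloride, CC(C)[Si](Cl)(C(C)C)C(C)C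
Why: Imidazole-promoted silylation of the phenol gives a bulky aryl silyl ether that tolerates n-BuLi at low temperature and is later cleaved by fluoride in the presence of benzyl ethers.

Step 5
Reactants: 9 (4-benzyloxy-3-methoxyphenyl)methanol
Product: 10 4-benzyloxy-3-methoxybenzyl bromide
Conditions: PBr3, Et2O, 0 °C
Reagents that add atoms: phosphorus tribromide, BrP(Br)Br
Why: SN2 bromination of an electron-rich benzylic alcohol with PBr3; the bromide is used at once because it solvolyses readily.

Step 6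
Reactants: 8 2-(3-methoxy-4-triisopropylsilyloxyphenyl)-1,3-dithiane; 4 (5R)-5-(l-menthyloxy)furan-2(5H)-one; 10 4-benzyloxy-3-methoxybenzyl bromide
Product: 13 (3R,4R,5R)-3-(4-benzyloxy-3-methoxybenzyl)-4-[2-(3-methoxy-4-triisopropylsilyloxyphenyl)-1,3-dithian-2-yl]-5-(l-menthyloxy)dihydrofuran-2(3H)-one, via lithiated dithiane 11 (not isolated), via lithium lactone enolate 12 (not isolated)
Conditions: n-BuLi, THF, −78 → −20 °C; 4, −78 °C; 10, DMPU, −78 °C → rt
Reagents that add atoms: none
Why: n-BuLi removes the C2 proton of dithiane 8 to give the sulfur-stabilised benzylic anion 11, a soft acyl-anion equivalent that adds 1,4 to C4 of butenolide 4, and the lithium enolate 12 so formed is C-alkylated at C3 by the benzylic bromide 10 in the same flask. The closest known reaction type is exactly this tandem Michael addition–enolate alkylation of lithiated 2-aryl-1,3-dithianes with 5-alkoxyfuran-2(5H)-ones; two C–C bonds are formed and no ring is closed. The C4 centre is controlled by the C5 acetal carbon: the nucleophile enters the flat butenolide on the face opposite the bulky menthyloxy group, giving the 4,5-trans relationship. The C3 centre is controlled by the new C4 substituent: the enolate is benzylated anti to the very large 2-aryl-dithianyl group, giving the 3,4-trans relationship, so both centres derive from the (5R) acetal and end as (3R,4R). The step needs 1,4- over 1,2-addition and C- over O-alkylation; the delocalised dithianyl anion and the unhindered β-carbon of the γ-alkoxybutenolide favour conjugate addition, and the soft benzylic bromide with DMPU favours C-alkylation.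

Step 7
Reactants: 13 the dithianyl lactone acetal
Product: 14 (3R,4R,5R)-3-(4-benzyloxy-3-methoxybenzyl)-4-(3-methoxy-4-triisopropylsilyloxybenzyl)-5-(l-menthyloxy)dihydrofuran-2(3H)-one
Conditions: Raney Ni (W-2, deactivated in refluxing acetone, washed neutral), EtOH/THF, rt → 50 °C
Reagents that add atoms: none
Why: Raney nickel desulfurisation (hydrogenolytic C–S cleavage) turns the dithiane carbon into the ring B benzylic CH2, and the deactivated catalyst at moderate temperature should spare the aryl benzyl ether, the silyl ether, the lactone acetal and the three stereocentres.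

Step 8
Reactants: 14 the silyl-protected lactone acetal
Product: 15 (3R,4R,5R)-3-(4-benzyloxy-3-methoxybenzyl)-4-(4-hydroxy-3-methoxybenzyl)-5-(l-menthyloxy)dihydrofuran-2(3H)-one
Conditions: TBAF, AcOH, THF, 0 °C
Reagents that add atoms: none
Why: Fluoride-mediated cleavage of the aryl silyl ether, buffered with acetic acid so that the base-sensitive lactone acetal and the C3/C4 centres are not exposed to basic fluoride or phenoxide.

Step 9
Reactants: 15 the phenolic lactone acetal
Product: 18 (3R,4R)-3-(4-benzyloxy-3-methoxybenzyl)-4-(4-hydroxy-3-methoxybenzyl)dihydrofuran-2(3H)-one, via ring-opened 4-oxo acid 16 (not isolated), via 4-hydroxy acid 17 (not isolated)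
Conditions: NaBH4, KOH, EtOH/H2O, 0 °C → rt; then 2 M HCl, rt
Reagents that add atoms: potassium hydroxide, [K+].[OH-] (its oxygen enters the carboxylate and can end as a lactone carboxyl oxygen)
Why: Hydroxide opens the pseudo-ester to the carboxylate aldehyde 16 with loss of menthol, NaBH4 present from the start reduces the aldehyde to 17 faster than the adjacent C4 centre can enolise, and acidification closes the γ-lactone (saponification, carbonyl reduction, lactonisation), so C5 ends as CH2 and C3/C4 keep the (3R,4R) trans arrangement.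

Step 10
Reactants: 19 (S)-but-3-en-2-ol; 20 (Z)-1,4-bis(benzyloxy)but-2-ene
Product: 21 (2S,3E)-5-(benzyloxy)pent-3-en-2-ol
Conditions: second-generation Grubbs catalyst RuCl2(=CHPh)(H2IMes)(PCy3) (cat.), 1,4-benzoquinone (cat.), CH2Cl2, 40 °C; (E)-isomer purified by chromatography
Reagents that add atoms: none
Why: Olefin cross-metathesis of the terminal alkene with a symmetrical internal alkene, driven by loss of ethylene, should give the thermodynamically favoured (E)-alkene without touching the carbinol centre, which comes from the purchased (S)-alcohol.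

Step 11
Reactants: 18 the ring B phenol lactone; 21 (2S,3E)-5-(benzyloxy)pent-3-en-2-ol
Product: 22 (3R,4R)-3-(4-benzyloxy-3-methoxybenzyl)-4-{4-[(2R,3E)-5-(benzyloxy)pent-3-en-2-yloxy]-3-methoxybenzyl}dihydrofuran-2(3H)-one
Conditions: PPh3, DIAD, toluene, 0 °C → rt
Reagents that add atoms: none
Why: Mitsunobu etherification in which the only free OH of 18, the ring B phenol, displaces the oxyphosphonium salt of the secondary allylic alcohol by SN2 with inversion, converting the (S)-carbinol into the (R)-aryl ether needed for the chirality transfer.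

Step 12
Reactants: 22 the (R)-allyl aryl ether
Product: 23 (3R,4R)-3-(4-benzyloxy-3-methoxybenzyl)-4-{3-[(2S,3E)-1-(benzyloxy)pent-3-en-2-yl]-4-hydroxy-5-methoxybenzyl}dihydrofuran-2(3H)-one
Conditions: Eu(fod)3 [tris(6,6,7,7,8,8,8-heptafluoro-2,2-dimethyl-3,5-octanedionato)europium] (cat.), CHCl3, 50 °C
Reagents that add atoms: none
Why: Lewis-acid-catalysed aromatic Claisen rearrangement ([3,3]-sigmatropic shift to the only free ortho position of ring B, then rearomatisation) through a chair transition state with the methyl group equatorial, which transfers the C–O stereocentre suprafacially across the (E)-allyl unit to the new benzylic carbon ((R)-ether to (S)-product with an (E)-propenyl group), while chelation of europium by the ether and methoxy oxygens allows a temperature at which lactone and benzyl ethers are safe.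

Step 13
Reactants: 23 the ortho-substituted phenol
Product: 24 (3R,4R)-3-(4-benzyloxy-3-methoxybenzyl)-4-{4-benzyloxy-3-[(2S,3E)-1-(benzyloxy)pent-3-en-2-yl]-5-methoxybenzyl}dihydrofuran-2(3H)-one
Conditions: BnBr, K2CO3, DMF, rt
Reagents that add atoms: benzyl bromide, BrCc1ccccc1
Why: Williamson benzylation with a weak base masks the new phenol, which would otherwise add to the aldehyde and ketone formed next (lactol or benzofuran formation), and K2CO3 is too weak to deprotonate the benzylic/allylic centre.

Step 14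
Reactants: 24 the propenyl compound
Product: 25 (2S)-3-(benzyloxy)-2-{2-benzyloxy-3-methoxy-5-[((3R,4R)-4-(4-benzyloxy-3-methoxybenzyl)-5-oxotetrahydrofuran-3-yl)methyl]phenyl}propanal
Conditions: O3 (dosed to the alkene), CH2Cl2/MeOH, −78 °C; PPh3, −78 °C → rt; used crude
Reagents that add atoms: ozone, [O-][O+]=O
Why: Ozonolysis with reductive work-up cleaves the only alkene, which reacts with ozone far faster than the alkoxyarenes when the dose is controlled, to the α-aryl aldehyde under neutral conditions at low temperature, so the benzylic centre should be retained.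

Step 15
Reactants: 25 the α-aryl aldehyde; 26 1-(benzyloxy)-4-bromo-2-methoxybenzene
Product: 29 (3R,4R)-3-(4-benzyloxy-3-methoxybenzyl)-4-{4-benzyloxy-3-[(2S)-3-(benzyloxy)-1-(4-benzyloxy-3-methoxyphenyl)-1-hydroxypropan-2-yl]-5-methoxybenzyl}dihydrofuran-2(3H)-one (both carbinol epimers), via aryllithium 27 (not isolated), via arylcerium dichloride 28 (not isolated)
Conditions: 26, n-BuLi, THF, −78 °C; CeCl3 (anhydrous), −78 °C; 25, −78 °C; aq. NH4Cl
Reagents that add atoms: none
Why: Bromine–lithium exchange and transmetalation to cerium give a strongly nucleophilic but weakly basic organocerium reagent whose 1,2-addition to the aldehyde at −78 °C should outrun enolisation of the α-aryl aldehyde and attack on the lactone; the new carbinol centre is uncontrolled and is removed by oxidation in the next step.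

Step 16
Reactants: 29 the benzylic alcohol
Product: 30 (3R,4R)-3-(4-benzyloxy-3-methoxybenzyl)-4-{4-benzyloxy-3-[(2S)-3-(benzyloxy)-1-(4-benzyloxy-3-methoxyphenyl)-1-oxopropan-2-yl]-5-methoxybenzyl}dihydrofuran-2(3H)-one
Conditions: Dess–Martin periodinane, CH2Cl2, 0 °C → rt
Reagents that add atoms: none
Why: Dess–Martin oxidation of the secondary benzylic alcohol to the aryl ketone under near-neutral conditions converges both carbinol epimers and should not epimerise the adjacent benzylic centre.

Step 17
Reactants: 30 the tetrabenzyl ketone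
Product: 31 (3R,4R)-3-(4-hydroxy-3-methoxybenzyl)-4-{4-hydroxy-3-[(2S)-3-hydroxy-1-(4-hydroxy-3-methoxyphenyl)-1-oxopropan-2-yl]-5-methoxybenzyl}dihydrofuran-2(3H)-one (CNP0191394.1)
Conditions: H2 (1 atm), Pd/C (10 % palladium on carbon), EtOAc/EtOH, rt, monitored
Reagents that add atoms: none
Why: Catalytic hydrogenolysis cleaves the three aryl benzyl ethers and the primary alkyl benzyl ether under neutral conditions, stopped before the electron-rich aryl ketone is reduced, so the α-keto benzylic centre and the lactone centres are retained and the target is released without acid or base.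

**Compound list**

1 | furfural | O=Cc1ccco1 | starting material
2 | 5-hydroxyfuran-2(5H)-one (racemic) | OC1C=CC(=O)O1 | intermediate
3 | (−)-menthol, (1R,2S,5R)-2-isopropyl-5-methylcyclohexanol | CC(C)[C@@H]1CC[C@@H](C)C[C@H]1O | starting material
4 | (5R)-5-(l-menthyloxy)furan-2(5H)-one | CC(C)[C@@H]1CC[C@@H](C)C[C@H]1O[C@H]1C=CC(=O)O1 | intermediate
5 | vanillin | COc1cc(C=O)ccc1O | starting material
6 | 1,3-propanedithiol | SCCCS | starting material
7 | 2-(4-hydroxy-3-methoxyphenyl)-1,3-dithiane | COc1cc(C2SCCCS2)ccc1O | intermediate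
8 | 2-(3-methoxy-4-triisopropylsilyloxyphenyl)-1,3-dithiane | COc1cc(C2SCCCS2)ccc1O[Si](C(C)C)(C(C)C)C(C)C | intermediate
9 | (4-benzyloxy-3-methoxyphenyl)methanol | COc1cc(CO)ccc1OCc1ccccc1 | starting material
10 | 4-benzyloxy-3-methoxybenzyl bromide | COc1cc(CBr)ccc1OCc1ccccc1 | intermediate
11 | 2-lithio-2-(3-methoxy-4-triisopropylsilyloxyphenyl)-1,3-dithiane (not isolated) | COc1cc(C2([Li])SCCCS2)ccc1O[Si](C(C)C)(C(C)C)C(C)C | intermediate
12 | lithium enolate of (4R,5R)-4-(2-aryl-1,3-dithian-2-yl)-5-(l-menthyloxy)dihydrofuran-2(3H)-one (not isolated) | [Li]OC1=C[C@@H](C2(c3ccc(O[Si](C(C)C)(C(C)C)C(C)C)c(OC)c3)SCCCS2)[C@H](O[C@@H]2C[C@H](C)CC[C@H]2C(C)C)O1 | intermediate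
13 | (3R,4R,5R)-3-(4-benzyloxy-3-methoxybenzyl)-4-[2-(3-methoxy-4-triisopropylsilyloxyphenyl)-1,3-dithian-2-yl]-5-(l-menthyloxy)dihydrofuran-2(3H)-one (3,4-trans, 4,5-trans) | COc1cc(C[C@H]2C(=O)O[C@@H](O[C@@H]3C[C@H](C)CC[C@H]3C(C)C)[C@@H]2C2(c3ccc(O[Si](C(C)C)(C(C)C)C(C)C)c(OC)c3)SCCCS2)ccc1OCc1ccccc1 | intermediate
14 | (3R,4R,5R)-3-(4-benzyloxy-3-methoxybenzyl)-4-(3-methoxy-4-triisopropylsilyloxybenzyl)-5-(l-menthyloxy)dihydrofuran-2(3H)-one | COc1cc(C[C@H]2C(=O)O[C@@H](O[C@@H]3C[C@H](C)CC[C@H]3C(C)C)[C@@H]2Cc2ccc(O[Si](C(C)C)(C(C)C)C(C)C)c(OC)c2)ccc1OCc1ccccc1 | intermediate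
15 | (3R,4R,5R)-3-(4-benzyloxy-3-methoxybenzyl)-4-(4-hydroxy-3-methoxybenzyl)-5-(l-menthyloxy)dihydrofuran-2(3H)-one | COc1cc(C[C@H]2C(=O)O[C@@H](O[C@@H]3C[C@H](C)CC[C@H]3C(C)C)[C@@H]2Cc2ccc(O)c(OC)c2)ccc1OCc1ccccc1 | intermediate
16 | (2R,3R)-2-(4-benzyloxy-3-methoxybenzyl)-3-(4-hydroxy-3-methoxybenzyl)-4-oxobutanoic acid (potassium salt in the flask, not isolated) | COc1cc(C[C@@H](C(=O)O)[C@H](C=O)Cc2ccc(O)c(OC)c2)ccc1OCc1ccccc1 | intermediate
17 | (2R,3R)-2-(4-benzyloxy-3-methoxybenzyl)-4-hydroxy-3-(4-hydroxy-3-methoxybenzyl)butanoic acid (potassium salt in the flask, not isolated) | COc1cc(C[C@@H](C(=O)O)[C@H](CO)Cc2ccc(O)c(OC)c2)ccc1OCc1ccccc1 | intermediate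
18 | (3R,4R)-3-(4-benzyloxy-3-methoxybenzyl)-4-(4-hydroxy-3-methoxybenzyl)dihydrofuran-2(3H)-one | COc1cc(C[C@H]2C(=O)OC[C@@H]2Cc2ccc(O)c(OC)c2)ccc1OCc1ccccc1 | intermediate
19 | (S)-but-3-en-2-ol | C[C@H](O)C=C | starting material
20 | (Z)-1,4-bis(benzyloxy)but-2-ene | c1ccccc1COC/C=C\COCc1ccccc1 | starting material
21 | (2S,3E)-5-(benzyloxy)pent-3-en-2-ol | C[C@H](O)/C=C/COCc1ccccc1 | intermediate
22 | (3R,4R)-3-(4-benzyloxy-3-methoxybenzyl)-4-{4-[(2R,3E)-5-(benzyloxy)pent-3-en-2-yloxy]-3-methoxybenzyl}dihydrofuran-2(3H)-one | COc1cc(C[C@H]2C(=O)OC[C@@H]2Cc2ccc(O[C@H](C)/C=C/COCc3ccccc3)c(OC)c2)ccc1OCc1ccccc1 | intermediate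
23 | (3R,4R)-3-(4-benzyloxy-3-methoxybenzyl)-4-{3-[(2S,3E)-1-(benzyloxy)pent-3-en-2-yl]-4-hydroxy-5-methoxybenzyl}dihydrofuran-2(3H)-one | COc1cc(C[C@H]2C(=O)OC[C@@H]2Cc2cc(OC)c(O)c([C@@H](COCc3ccccc3)/C=C/C)c2)ccc1OCc1ccccc1 | intermediate
24 | (3R,4R)-3-(4-benzyloxy-3-methoxybenzyl)-4-{4-benzyloxy-3-[(2S,3E)-1-(benzyloxy)pent-3-en-2-yl]-5-methoxybenzyl}dihydrofuran-2(3H)-one | COc1cc(C[C@H]2C(=O)OC[C@@H]2Cc2cc(OC)c(OCc3ccccc3)c([C@@H](COCc3ccccc3)/C=C/C)c2)ccc1OCc1ccccc1 | intermediate
25 | (2S)-3-(benzyloxy)-2-{2-benzyloxy-3-methoxy-5-[((3R,4R)-4-(4-benzyloxy-3-methoxybenzyl)-5-oxotetrahydrofuran-3-yl)methyl]phenyl}propanal | COc1cc(C[C@H]2C(=O)OC[C@@H]2Cc2cc(OC)c(OCc3ccccc3)c([C@@H](COCc3ccccc3)C=O)c2)ccc1OCc1ccccc1 | intermediate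
26 | 1-(benzyloxy)-4-bromo-2-methoxybenzene | COc1cc(Br)ccc1OCc1ccccc1 | starting material
27 | (4-benzyloxy-3-methoxyphenyl)lithium (not isolated) | COc1cc([Li])ccc1OCc1ccccc1 | intermediate
28 | (4-benzyloxy-3-methoxyphenyl)cerium dichloride (not isolated) | COc1cc([Ce](Cl)Cl)ccc1OCc1ccccc1 | intermediate
29 | (3R,4R)-3-(4-benzyloxy-3-methoxybenzyl)-4-{4-benzyloxy-3-[(2S)-3-(benzyloxy)-1-(4-benzyloxy-3-methoxyphenyl)-1-hydroxypropan-2-yl]-5-methoxybenzyl}dihydrofuran-2(3H)-one, both carbinol epimers | COc1cc(C[C@H]2C(=O)OC[C@@H]2Cc2cc(OC)c(OCc3ccccc3)c([C@@H](COCc3ccccc3)C(O)c3ccc(OCc4ccccc4)c(OC)c3)c2)ccc1OCc1ccccc1 | intermediate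
30 | (3R,4R)-3-(4-benzyloxy-3-methoxybenzyl)-4-{4-benzyloxy-3-[(2S)-3-(benzyloxy)-1-(4-benzyloxy-3-methoxyphenyl)-1-oxopropan-2-yl]-5-methoxybenzyl}dihydrofuran-2(3H)-one | COc1cc(C[C@H]2C(=O)OC[C@@H]2Cc2cc(OC)c(OCc3ccccc3)c([C@@H](COCc3ccccc3)C(=O)c3ccc(OCc4ccccc4)c(OC)c3)c2)ccc1OCc1ccccc1 | intermediate
31 | (3R,4R)-3-(4-hydroxy-3-methoxybenzyl)-4-{4-hydroxy-3-[(2S)-3-hydroxy-1-(4-hydroxy-3-methoxyphenyl)-1-oxopropan-2-yl]-5-methoxybenzyl}dihydrofuran-2(3H)-one (CNP0191394.1) | COc1cc(C[C@H]2C(=O)OC[C@@H]2Cc2cc(OC)c(O)c([C@@H](CO)C(=O)c3ccc(O)c(OC)c3)c2)ccc1O | target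

**Step count**

Total: 17 steps. Longest linear sequence: 13 steps (1, 2, 6, 7, 8, 9, 11, 12, 13, 14, 15, 16, 17; the branch from vanillin through 3 and 4 is equally long).

**Steps most likely to fail**

The key step has close precedent in its reaction class; the three weakest points lie in building the ring B side chain.

1. Step 11 (Mitsunobu etherification). The phenoxide may attack the γ-carbon of the allylic oxyphosphonium salt (SN2′), giving the regioisomeric ether, and an ion-pair pathway may erode the configuration; both would lower the stereochemical purity of the side-chain centre after the rearrangement. The fallback sets out from 18 and builds the C–O bond on a propargylic alcohol, where no low-energy SN2′ channel exists. Benzyl propargyl ether is lithiated (n-BuLi, THF, −78 °C) and acylated with N-methoxy-N-methylacetamide to 5-(benzyloxy)pent-3-yn-2-one F1. Noyori asymmetric transfer hydrogenation (RuCl(p-cymene)[(S,S)-TsDPEN], i-PrOH, rt) should give (S)-5-(benzyloxy)pent-3-yn-2-ol F2. Mitsunobu reaction of F2 with 18 (PPh3, DIAD, toluene) should give, with inversion, the (R)-propargyl aryl ether (3R,4R)-3-(4-benzyloxy-3-methoxybenzyl)-4-{4-[(2R)-5-(benzyloxy)pent-3-yn-2-yloxy]-3-methoxybenzyl}dihydrofuran-2(3H)-one F3. Ruthenium-catalysed trans-hydrogenation of the alkyne (Cp*RuCl(cod), AgOTf, H2, CH2Cl2) then gives the (E)-alkene and comes back to the route at 22.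

2. Step 12 (aromatic Claisen rearrangement). The secondary allylic ether may ionise at the Lewis acid, or part of the material may rearrange through the chair with an axial methyl group (giving the (Z)-alkene of opposite configuration), so the chirality transfer may be incomplete; cleavage back to the phenol is also possible. The fallback sets out from 18 and gives up stereocontrol in favour of a robust rearrangement followed by separation. Mitsunobu reaction of 18 with purchased (Z)-4-(benzyloxy)but-2-en-1-ol (PPh3, DIAD) gives the primary allyl ether (3R,4R)-3-(4-benzyloxy-3-methoxybenzyl)-4-{4-[(Z)-4-(benzyloxy)but-2-enyloxy]-3-methoxybenzyl}dihydrofuran-2(3H)-one F4. Thermal Claisen rearrangement (N,N-diethylaniline, 190 °C) gives the ortho-[1-(benzyloxy)but-3-en-2-yl]phenol F5 as both epimers at the new benzylic carbon. Benzylation (BnBr, K2CO3, DMF) and separation of the two diastereomers by preparative HPLC on a chiral stationary phase give the (S)-configured benzyl ether (3R,4R)-3-(4-benzyloxy-3-methoxybenzyl)-4-{4-benzyloxy-3-[(2S)-1-(benzyloxy)but-3-en-2-yl]-5-methoxybenzyl}dihydrofuran-2(3H)-one F6. Ozonolysis of F6 (O3, CH2Cl2/MeOH, −78 °C; PPh3) comes back to the route at 25.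

3. Step 15 (aryl addition to the α-aryl aldehyde). The organometallic may enolise the aldehyde (loss of the benzylic configuration), trigger β-elimination of benzyl alcohol, or attack the lactone. The fallback sets out from 25 and replaces carbonyl addition and oxidation by a base-free acyl cross-coupling. Pinnick oxidation (NaClO2, NaH2PO4, 2-methyl-2-butene, t-BuOH/H2O) gives the acid (2S)-3-(benzyloxy)-2-{2-benzyloxy-3-methoxy-5-[((3R,4R)-4-(4-benzyloxy-3-methoxybenzyl)-5-oxotetrahydrofuran-3-yl)methyl]phenyl}propanoic acid F7. Coupling with ethanethiol (EDC·HCl, HOBt, CH2Cl2, 0 °C, no DMAP to avoid a ketene) gives the S-ethyl thioester F8. Liebeskind–Srogl coupling of F8 with (4-benzyloxy-3-methoxyphenyl)boronic acid (Pd2(dba)3, tri(2-furyl)phosphine, copper thiophene-2-carboxylate Cu(O2C-C4H3S) with monovalent copper, THF, 50 °C) gives the ketone directly and comes back to the route at 30, bypassing 29 and step 16.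

**Further compounds**

F1 | step 11 | 5-(benzyloxy)pent-3-yn-2-one | CC(=O)C#CCOCc1ccccc1
F2 | step 11 | (S)-5-(benzyloxy)pent-3-yn-2-ol | C[C@H](O)C#CCOCc1ccccc1
F3 | step 11 | (3R,4R)-3-(4-benzyloxy-3-methoxybenzyl)-4-{4-[(2R)-5-(benzyloxy)pent-3-yn-2-yloxy]-3-methoxybenzyl}dihydrofuran-2(3H)-one | COc1cc(C[C@H]2C(=O)OC[C@@H]2Cc2ccc(O[C@H](C)C#CCOCc3ccccc3)c(OC)c2)ccc1OCc1ccccc1
F4 | step 12 | (3R,4R)-3-(4-benzyloxy-3-methoxybenzyl)-4-{4-[(Z)-4-(benzyloxy)but-2-enyloxy]-3-methoxybenzyl}dihydrofuran-2(3H)-one | COc1cc(C[C@H]2C(=O)OC[C@@H]2Cc2ccc(OC/C=C\COCc3ccccc3)c(OC)c2)ccc1OCc1ccccc1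
F5 | step 12 | (3R,4R)-3-(4-benzyloxy-3-methoxybenzyl)-4-{3-[1-(benzyloxy)but-3-en-2-yl]-4-hydroxy-5-methoxybenzyl}dihydrofuran-2(3H)-one, both side-chain epimers | COc1cc(C[C@H]2C(=O)OC[C@@H]2Cc2cc(OC)c(O)c(C(COCc3ccccc3)C=C)c2)ccc1OCc1ccccc1
F6 | step 12 | (3R,4R)-3-(4-benzyloxy-3-methoxybenzyl)-4-{4-benzyloxy-3-[(2S)-1-(benzyloxy)but-3-en-2-yl]-5-methoxybenzyl}dihydrofuran-2(3H)-one | COc1cc(C[C@H]2C(=O)OC[C@@H]2Cc2cc(OC)c(OCc3ccccc3)c([C@@H](COCc3ccccc3)C=C)c2)ccc1OCc1ccccc1
F7 | step 15 | (2S)-3-(benzyloxy)-2-{2-benzyloxy-3-methoxy-5-[((3R,4R)-4-(4-benzyloxy-3-methoxybenzyl)-5-oxotetrahydrofuran-3-yl)methyl]phenyl}propanoic acid | COc1cc(C[C@H]2C(=O)OC[C@@H]2Cc2cc(OC)c(OCc3ccccc3)c([C@@H](COCc3ccccc3)C(=O)O)c2)ccc1OCc1ccccc1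
F8 | step 15 | S-ethyl (2S)-3-(benzyloxy)-2-{2-benzyloxy-3-methoxy-5-[((3R,4R)-4-(4-benzyloxy-3-methoxybenzyl)-5-oxotetrahydrofuran-3-yl)methyl]phenyl}propanethioate | COc1cc(C[C@H]2C(=O)OC[C@@H]2Cc2cc(OC)c(OCc3ccccc3)c([C@@H](COCc3ccccc3)C(=O)SCC)c2)ccc1OCc1ccccc1
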